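**Retrosynthetic overview**
1. The C10–O ester bond is cut last: a macrocyclic C10 alcohol (C13 silyl-protected) plus (2R,3S)-3-silyloxy-2-methylbutanoic acid (fragment C, from a Brown syn-crotylation of acetaldehyde).
2. The only ring, the 14-membered carbocycle, is closed at C12–C13 by a nickel-catalysed reductive alkyne–aldehyde macrocyclisation of a linear ynal; this also sets the 11E alkene and C13.
3. The linear ynal comes from a palladium-catalysed B-alkyl Suzuki–Miyaura coupling at C4–C5 of a (Z)-vinyl iodide (fragment A, C13–C4) with a homoallylic iodide (fragment B, C5–C12).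
4. Fragment A: 5,6-dihydro-2H-pyran-2-one plus an isopropenyl borate (rhodium-catalysed asymmetric 1,4-addition sets C1), then an α-iodo Wittig olefination (3Z).
5. Fragment B: but-3-yn-1-ol, Me3Al and oxirane (zirconium-catalysed carboalumination sets 7E), then propynylmagnesium bromide and ynone transfer hydrogenation (sets C10).

Assumption 1: ring atoms are labelled C1–C14 in the order of the target SMILES (C1 carries the isopropenyl group, C3=C4 is Z, C7=C8 and C11=C12 are E, C10 carries the ester oxygen, C13 the free hydroxyl); the target is 1S,10R,13S with a 2R,3S acyl group.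
Assumption 2: NHC* = (4R,5R)-1,3-bis(2-isopropylphenyl)-4,5-diphenyl-4,5-dihydroimidazol-2-ylidene, taken as the antipode that directs Re-face attack at C13 in step 21; its mirror image is used if a model coupling shows the opposite sense.

**Fragment A**

Step 1
Reactants: 1 5,6-dihydro-2H-pyran-2-one; 2 potassium trifluoro(prop-1-en-2-yl)borate
Product: 3 (4S)-4-(prop-1-en-2-yl)oxan-2-one
Conditions: [Rh(cod)2]BF4 (3 mol %), (S)-BINAP (3.3 mol %), toluene/H2O 10:1, 100 °C
Reagents that add atoms: none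
Why: Hayashi–Miyaura asymmetric 1,4-addition, in which the isopropenyl–rhodium/(S)-BINAP species (monovalent rhodium) inserts the enoate on the same face as in the (S)-selective aryl additions to this lactone, so C1 is set as S.

Step 2
Reactants: 3
Product: 4 (3S)-5-hydroxy-N-methoxy-N-methyl-3-(prop-1-en-2-yl)pentanamide
Conditions: MeNH(OMe)·HCl, i-PrMgCl, THF, −20 → 0 °C
Reagents that add atoms: N,O-dimethylhydroxylamine hydrochloride, CNOC.Cl
Why: Weinreb aminolysis of the lactone by the chloromagnesium amide opens the ring to a stable hydroxy amide and differentiates the two arms at C1 (amide arm = C14–C13, hydroxyethyl arm = C2–C3) without touching the stereocentre.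

Step 3
Reactants: 4
Product: 5 (3S)-N-methoxy-N-methyl-5-oxo-3-(prop-1-en-2-yl)pentanamide
Conditions: Dess–Martin periodinane, CH2Cl2, 0 °C → rt
Reagents that add atoms: none
Why: Dess–Martin oxidation of the primary alcohol stops at the aldehyde under neutral conditions, and the stereocentre is β to both carbonyls so it cannot epimerise.

Step 4
Reactants: 6 iodoethane
Product: 7 ethyltriphenylphosphonium iodide
Conditions: PPh3, toluene, 100 °C
Reagents that add atoms: triphenylphosphine, c1ccc(cc1)P(c1ccccc1)c1ccccc1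
Why: SN2 quaternisation of triphenylphosphine by a primary iodide gives the Wittig salt cleanly.

Step 5
Reactants: 5; 7
Product: 11 (3S,5Z)-6-iodo-N-methoxy-N-methyl-3-(prop-1-en-2-yl)hept-5-enamide, via ethylidenetriphenylphosphorane 8 (not isolated), via (1-iodoethyl)triphenylphosphonium iodide 9 (not isolated), via (1-iodoethylidene)triphenylphosphorane 10 (not isolated)
Conditions: 7, n-BuLi, THF, 0 °C; I2, −78 °C; NaN(SiMe3)2, −20 °C; 5, −78 → −20 °C
Reagents that add atoms: iodine, II
Why: Zhao α-iodo Wittig olefination, in which the non-stabilised iodo ylide adds under kinetic control to give the (Z)-2-iodo-2-alkene (iodine cis to the chain, typically about 8:1 or better), while the Weinreb amide is inert to the ylide at low temperature.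

**Fragment B**

Step 6
Reactants: 12 but-3-yn-1-ol
Product: 13 tert-butyl(but-3-yn-1-yloxy)dimethylsilane
Conditions: TBSCl, imidazole, DMF, rt
Reagents that add atoms: tert-butyldimethylsilyl chloride, CC(C)(C)[Si](C)(C)Cl
Why: Standard silylation masks the hydroxyl (future C10 oxygen) for the organoaluminium chemistry.

Step 7
Reactants: 13; 14 oxirane
Product: 17 (3E)-6-[(tert-butyldimethylsilyl)oxy]-4-methylhex-3-en-1-ol, via alkenyldimethylalane 15 (not isolated), via lithium alkenylalanate 16 (not isolated)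
Conditions: Me3Al, Cp2ZrCl2 (25 mol %), CH2Cl2, rt; n-BuLi, hexane/THF, 0 °C; 14, −30 °C → rt
Reagents that add atoms: trimethylaluminium, C[Al](C)C
Why: Negishi zirconium-catalysed carboalumination adds methyl and aluminium syn across the terminal alkyne, which fixes the 7E trisubstituted alkene, and the alkenyl group of the derived alanate opens oxirane with retention of geometry to add C6–C5.

Step 8
Reactants: 17
Product: 18 tert-butyl{[(3E)-6-iodo-3-methylhex-3-en-1-yl]oxy}dimethylsilane
Conditions: I2, PPh3, imidazole, CH2Cl2, 0 °C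
Reagents that add atoms: iodine, II
Why: Appel-type iodination converts the primary homoallylic alcohol to the iodide by SN2 without touching the alkene or the silyl ether.

Step 9
Reactants: 18
Product: 19 (3E)-6-iodo-3-methylhex-3-en-1-ol
Conditions: CSA (10 mol %), MeOH, 0 °C
Reagents that add atoms: none
Why: Acid-catalysed methanolysis removes the primary TBS ether quickly, and the alkyl iodide and the alkene are stable to it.

Step 10
Reactants: 19
Product: 20 (3E)-6-iodo-3-methylhex-3-enal
Conditions: Dess–Martin periodinane, NaHCO3, CH2Cl2, 0 °C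
Reagents that add atoms: none
Why: Buffered Dess–Martin oxidation gives the β,γ-unsaturated aldehyde without base, and it is used crude at once so the alkene does not move into conjugation.

Step 11
Reactants: 20; 21 prop-1-yn-1-ylmagnesium bromide
Product: 22 (6E)-9-iodo-6-methylnon-6-en-2-yn-4-ol (racemic)
Conditions: THF, −78 °C
Reagents that add atoms: none
Why: Grignard 1,2-addition of the alkynyl nucleophile at −78 °C is faster than enolisation of the aldehyde and does not touch the primary iodide.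

Step 12
Reactants: 22
Product: 23 (6E)-9-iodo-6-methylnon-6-en-2-yn-4-one
Conditions: Dess–Martin periodinane, NaHCO3, CH2Cl2, 0 °C
Reagents that add atoms: none
Why: Dess–Martin oxidation of the propargylic alcohol to the ynone proceeds under neutral buffered conditions that do not isomerise the β,γ-alkene.

Step 13
Reactants: 23
Product: 24 (4R,6E)-9-iodo-6-methylnon-6-en-2-yn-4-ol
Conditions: Ru[(R,R)-TsNCH(Ph)CH(Ph)NH](p-cymene) (2 mol %), i-PrOH, rt
Reagents that add atoms: none
Why: Noyori asymmetric transfer hydrogenation of the ynone is base-free and reduces only the C=O; since the (S,S)-catalyst gives (S)-alkynols, the (R,R)-catalyst sets C10 as R.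

Step 14
Reactants: 24
Product: 25 triethyl{[(4R,6E)-9-iodo-6-methylnon-6-en-2-yn-4-yl]oxy}silane
Conditions: Et3SiCl, imidazole, CH2Cl2, 0 °C
Reagents that add atoms: chlorotriethylsilane, CC[Si](CC)(CC)Cl
Why: Silylation gives a C10 TES ether that survives organolithium, aqueous base, i-Bu2AlH and nickel/silane conditions, yet can later be removed in the presence of a TIPS ether.

**Fragment C**

Step 15
Reactants: 26 (Z)-but-2-ene; 27 acetaldehyde
Product: 31 (2S,3S)-3-methylpent-4-en-2-ol, via (Z)-crotylpotassium 28 (not isolated), via potassium crotyl(methoxy)borate complex 29 (not isolated), via (Z)-crotyldiisopinocampheylborane 30 (not isolated)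
Conditions: KOt-Bu, n-BuLi, THF, −78 → −45 °C; (+)-Ipc2BOMe, −78 °C; BF3·OEt2; 27, −78 °C; NaOH, H2O2
Reagents that add atoms: none
Why: Brown asymmetric crotylboration through a closed chair transition state, in which the Z-crotyl geometry gives the syn relationship and the Ipc groups of the (+)-Ipc2BOMe-derived borane direct Re-face attack on acetaldehyde, setting 2S,3S (the future 3S,2R centres of the acyl group).

Step 16
Reactants: 31
Product: 32 tert-butyldimethyl{[(2S,3S)-3-methylpent-4-en-2-yl]oxy}silane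
Conditions: TBSCl, imidazole, DMF, rt
Reagents that add atoms: tert-butyldimethylsilyl chloride, CC(C)(C)[Si](C)(C)Cl
Why: Silylation of the secondary alcohol protects it for the oxidations and makes the volatile alcohol easy to separate from isopinocampheol.

Step 17
Reactants: 32
Product: 34 (2R,3S)-3-[(tert-butyldimethylsilyl)oxy]-2-methylbutanal, via secondary ozonide 33 (not isolated)
Conditions: O3, CH2Cl2, −78 °C; PPh3, −78 °C → rt
Reagents that add atoms: ozone, [O-][O+]=O
Why: Ozonolysis with reductive work-up cleaves the vinyl group to the aldehyde under neutral conditions, so the α-methyl centre does not epimerise.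

Step 18
Reactants: 34
Product: 35 (2R,3S)-3-[(tert-butyldimethylsilyl)oxy]-2-methylbutanoic acid
Conditions: NaClO2, NaH2PO4, 2-methylbut-2-ene, t-BuOH/H2O, 0 °C
Reagents that add atoms: sodium chlorite, [Na+].[O-]Cl=O
Why: Pinnick oxidation converts the aldehyde to the acid at buffered pH without epimerising the α-centre or cleaving the silyl ether.

**Coupling and endgame**

Step 19
Reactants: 25; 11
Product: 38 (3S,5Z,9E,12R)-N-methoxy-N,6,10-trimethyl-3-(prop-1-en-2-yl)-12-[(triethylsilyl)oxy]pentadeca-5,9-dien-13-ynamide, via homoallylic alkyllithium 36 (not isolated), via lithium methoxyborinate complex 37 (not isolated)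
Conditions: 25, t-BuLi (2.1 equiv), Et2O, −78 °C; 9-MeO-9-BBN, THF, −78 °C → rt; 11, Pd(dppf)Cl2 (5 mol %), AsPh3, Cs2CO3, DMF/H2O, rt
Reagents that add atoms: none
Why: B-alkyl Suzuki–Miyaura coupling, in which lithium–iodine exchange and capture by the methoxyborane give a borinate that transmetalates to the alkenylpalladium iodide (divalent palladium) formed from 11, and reductive elimination makes C4–C5 with retention of the Z geometry.

Step 20
Reactants: 38
Product: 40 (3S,5Z,9E,12R)-6,10-dimethyl-3-(prop-1-en-2-yl)-12-[(triethylsilyl)oxy]pentadeca-5,9-dien-13-ynal, via aluminium hemiaminal chelate 39 (not isolated)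
Conditions: i-Bu2AlH, THF, −78 °C
Reagents that add atoms: none
Why: Weinreb amide reduction stops at the chelated tetrahedral intermediate, which releases the C13 aldehyde only on work-up, so there is no over-reduction and the alkyne and silyl ether are untouched.

Step 21
Reactants: 40
Product: 41 triethyl({(1R,2E,4S,6S,8Z,12E)-3,9,13-trimethyl-6-(prop-1-en-2-yl)-4-[(triisopropylsilyl)oxy]cyclotetradeca-2,8,12-trien-1-yl}oxy)silane (C10–OTES, C13–OTIPS macrocycle)
Conditions: Ni(cod)2 (20 mol %), NHC*·HBF4 (20 mol %), KOt-Bu (20 mol %), i-Pr3SiH (3 equiv), THF, rt, 40 added over 8 h (0.002 M)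
Reagents that add atoms: triisopropylsilane, CC(C)[SiH](C(C)C)C(C)C
Why: Proposed new method: a zerovalent nickel complex of the C2-symmetric carbene NHC* binds the aldehyde and the alkyne of 40, and oxidative cyclisation gives an oxanickelacyclopentene with the new C12–C13 bond at the methyl-bearing alkyne carbon (a small carbene and the branched C10 both favour this endo mode, hence the 14-membered ring); σ-bond metathesis with i-Pr3SiH then forms the O–Si bond and a vinylnickel hydride, and C–H reductive elimination puts H on C11 syn to C13 (11E), while the chiral carbene is meant to force attack on the Re face of C13 and override the weak bias from C1, setting 13S; the closest known reactions are the achiral nickel/carbene/silane reductive macrocyclisations of ynals and the intermolecular enantioselective aldehyde–alkyne reductive couplings with chiral carbenes, and the new element is catalyst-controlled face selectivity in the ring closure.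

Step 22
Reactants: 41
Product: 42 (1R,2E,4S,6S,8Z,12E)-3,9,13-trimethyl-6-(prop-1-en-2-yl)-4-[(triisopropylsilyl)oxy]cyclotetradeca-2,8,12-trien-1-ol
Conditions: PPTS (20 mol %), MeOH/CH2Cl2, 0 °C
Reagents that add atoms: none
Why: Mild acid-catalysed methanolysis removes the TES ether at C10 far faster than the hindered TIPS ether at C13, which frees only the hydroxyl that is to be acylated.

Step 23
Reactants: 42; 35
Product: 44 (1R,2E,4S,6S,8Z,12E)-3,9,13-trimethyl-6-(prop-1-en-2-yl)-4-[(triisopropylsilyl)oxy]cyclotetradeca-2,8,12-trien-1-yl (2R,3S)-3-[(tert-butyldimethylsilyl)oxy]-2-methylbutanoate, via Yamaguchi mixed anhydride 43 (not isolated)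
Conditions: 35, 2,4,6-Cl3C6H2COCl, Et3N, THF, rt; 42, DMAP, toluene, rt
Reagents that add atoms: none
Why: Yamaguchi esterification acylates the hindered secondary allylic alcohol through the mixed anhydride with retention at C10 (the C–O bond is not broken) and little α-epimerisation of the β-silyloxy acid.

Step 24
Reactants: 44
Product: 45 (1R,2E,4S,6S,8Z,12E)-4-hydroxy-3,9,13-trimethyl-6-(prop-1-en-2-yl)cyclotetradeca-2,8,12-trien-1-yl (2R,3S)-3-hydroxy-2-methylbutanoate (CNP0328880.1)
Conditions: HF·pyridine, pyridine, THF, 0 °C → rt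
Reagents that add atoms: none
Why: Buffered fluoride desilylation removes the TIPS and TBS ethers without cleaving the ester, and acyl migration from C10 to C13 is blocked by the E alkene between them.

**Compound list**
1 | 5,6-dihydro-2H-pyran-2-one | O=C1C=CCCO1 | starting material
2 | potassium trifluoro(prop-1-en-2-yl)borate | [K+].C=C(C)[B-](F)(F)F | starting material
3 | (4S)-4-(prop-1-en-2-yl)oxan-2-one | C=C(C)[C@H]1CCOC(=O)C1 | intermediate
4 | (3S)-5-hydroxy-N-methoxy-N-methyl-3-(prop-1-en-2-yl)pentanamide | C=C(C)[C@H](CC(=O)N(C)OC)CCO | intermediate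
5 | (3S)-N-methoxy-N-methyl-5-oxo-3-(prop-1-en-2-yl)pentanamide | C=C(C)[C@H](CC(=O)N(C)OC)CC=O | intermediate
6 | iodoethane | CCI | starting material
7 | ethyltriphenylphosphonium iodide | CC[P+](c1ccccc1)(c1ccccc1)c1ccccc1.[I-] | intermediate
8 | ethylidenetriphenylphosphorane | CC=P(c1ccccc1)(c1ccccc1)c1ccccc1 | intermediate
9 | (1-iodoethyl)triphenylphosphonium iodide | CC(I)[P+](c1ccccc1)(c1ccccc1)c1ccccc1.[I-] | intermediate
10 | (1-iodoethylidene)triphenylphosphorane | CC(I)=P(c1ccccc1)(c1ccccc1)c1ccccc1 | intermediate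
11 | (3S,5Z)-6-iodo-N-methoxy-N-methyl-3-(prop-1-en-2-yl)hept-5-enamide | C=C(C)[C@H](CC(=O)N(C)OC)C/C=C(/C)I | intermediate
12 | but-3-yn-1-ol | C#CCCO | starting material
13 | tert-butyl(but-3-yn-1-yloxy)dimethylsilane | C#CCCO[Si](C)(C)C(C)(C)C | intermediate
14 | oxirane | C1CO1 | starting material
15 | {(1E)-4-[(tert-butyldimethylsilyl)oxy]-2-methylbut-1-en-1-yl}dimethylalane | C[Al](C)/C=C(\C)CCO[Si](C)(C)C(C)(C)C | intermediate
16 | lithium butyl{(1E)-4-[(tert-butyldimethylsilyl)oxy]-2-methylbut-1-en-1-yl}dimethylaluminate | [Li+].CCCC[Al-](C)(C)/C=C(\C)CCO[Si](C)(C)C(C)(C)C | intermediate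
17 | (3E)-6-[(tert-butyldimethylsilyl)oxy]-4-methylhex-3-en-1-ol | OCC/C=C(\C)CCO[Si](C)(C)C(C)(C)C | intermediate
18 | tert-butyl{[(3E)-6-iodo-3-methylhex-3-en-1-yl]oxy}dimethylsilane | ICC/C=C(\C)CCO[Si](C)(C)C(C)(C)C | intermediate
19 | (3E)-6-iodo-3-methylhex-3-en-1-ol | ICC/C=C(\C)CCO | intermediate
20 | (3E)-6-iodo-3-methylhex-3-enal | ICC/C=C(\C)CC=O | intermediate
21 | prop-1-yn-1-ylmagnesium bromide | CC#C[Mg]Br | starting material
22 | (6E)-9-iodo-6-methylnon-6-en-2-yn-4-ol, racemic | ICC/C=C(\C)CC(O)C#CC | intermediate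
23 | (6E)-9-iodo-6-methylnon-6-en-2-yn-4-one | ICC/C=C(\C)CC(=O)C#CC | intermediate
24 | (4R,6E)-9-iodo-6-methylnon-6-en-2-yn-4-ol | ICC/C=C(\C)C[C@@H](O)C#CC | intermediate
25 | triethyl{[(4R,6E)-9-iodo-6-methylnon-6-en-2-yn-4-yl]oxy}silane | ICC/C=C(\C)C[C@@H](O[Si](CC)(CC)CC)C#CC | intermediate
26 | (Z)-but-2-ene | C/C=C\C | starting material
27 | acetaldehyde | CC=O | starting material
28 | (Z)-but-2-en-1-ylpotassium | C/C=C\C[K] | intermediate
29 | potassium [(Z)-but-2-en-1-yl]bis(isopinocampheyl)(methoxy)borate, Ipc groups as in (+)-Ipc2BOMe | [K+].CO[B-](C/C=C\C)([C@H]1C[C@H]2C[C@@H]([C@@H]1C)C2(C)C)[C@H]1C[C@H]2C[C@@H]([C@@H]1C)C2(C)C | intermediate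
30 | [(Z)-but-2-en-1-yl]bis(isopinocampheyl)borane, Ipc groups as in (+)-Ipc2BOMe | C/C=C\CB([C@H]1C[C@H]2C[C@@H]([C@@H]1C)C2(C)C)[C@H]1C[C@H]2C[C@@H]([C@@H]1C)C2(C)C | intermediate
31 | (2S,3S)-3-methylpent-4-en-2-ol | C=C[C@H](C)[C@H](C)O | intermediate
32 | tert-butyldimethyl{[(2S,3S)-3-methylpent-4-en-2-yl]oxy}silane | C=C[C@H](C)[C@H](C)O[Si](C)(C)C(C)(C)C | intermediate
33 | 3-{(2R,3S)-3-[(tert-butyldimethylsilyl)oxy]butan-2-yl}-1,2,4-trioxolane (both epimers at the ring carbon) | C1OC(OO1)[C@H](C)[C@H](C)O[Si](C)(C)C(C)(C)C | intermediate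
34 | (2R,3S)-3-[(tert-butyldimethylsilyl)oxy]-2-methylbutanal | O=C[C@H](C)[C@H](C)O[Si](C)(C)C(C)(C)C | intermediate
35 | (2R,3S)-3-[(tert-butyldimethylsilyl)oxy]-2-methylbutanoic acid | OC(=O)[C@H](C)[C@H](C)O[Si](C)(C)C(C)(C)C | intermediate
36 | {(3E,6R)-4-methyl-6-[(triethylsilyl)oxy]non-3-en-7-yn-1-yl}lithium | [Li]CC/C=C(\C)C[C@@H](O[Si](CC)(CC)CC)C#CC | intermediate
37 | lithium 9-methoxy-9-{(3E,6R)-4-methyl-6-[(triethylsilyl)oxy]non-3-en-7-yn-1-yl}-9-boranuidabicyclo[3.3.1]nonane | [Li+].CO[B-]1(CC/C=C(\C)C[C@@H](O[Si](CC)(CC)CC)C#CC)C2CCCC1CCC2 | intermediate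
38 | (3S,5Z,9E,12R)-N-methoxy-N,6,10-trimethyl-3-(prop-1-en-2-yl)-12-[(triethylsilyl)oxy]pentadeca-5,9-dien-13-ynamide | C=C(C)[C@H](CC(=O)N(C)OC)C/C=C(/C)CC/C=C(\C)C[C@@H](O[Si](CC)(CC)CC)C#CC | intermediate
39 | O-(diisobutylalumanyl) hemiaminal of 38 at C1 (tetrahedral adduct, both C1 epimers) | C=C(C)[C@H](CC(O[Al](CC(C)C)CC(C)C)N(C)OC)C/C=C(/C)CC/C=C(\C)C[C@@H](O[Si](CC)(CC)CC)C#CC | intermediate
40 | (3S,5Z,9E,12R)-6,10-dimethyl-3-(prop-1-en-2-yl)-12-[(triethylsilyl)oxy]pentadeca-5,9-dien-13-ynal | C=C(C)[C@H](CC=O)C/C=C(/C)CC/C=C(\C)C[C@@H](O[Si](CC)(CC)CC)C#CC | intermediate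
41 | triethyl({(1R,2E,4S,6S,8Z,12E)-3,9,13-trimethyl-6-(prop-1-en-2-yl)-4-[(triisopropylsilyl)oxy]cyclotetradeca-2,8,12-trien-1-yl}oxy)silane | C=C(C)[C@H]1C/C=C(/C)CC/C=C(\C)C[C@@H](O[Si](CC)(CC)CC)/C=C(\C)[C@@H](O[Si](C(C)C)(C(C)C)C(C)C)C1 | intermediate
42 | (1R,2E,4S,6S,8Z,12E)-3,9,13-trimethyl-6-(prop-1-en-2-yl)-4-[(triisopropylsilyl)oxy]cyclotetradeca-2,8,12-trien-1-ol | C=C(C)[C@H]1C/C=C(/C)CC/C=C(\C)C[C@@H](O)/C=C(\C)[C@@H](O[Si](C(C)C)(C(C)C)C(C)C)C1 | intermediate
43 | (2R,3S)-3-[(tert-butyldimethylsilyl)oxy]-2-methylbutanoic 2,4,6-trichlorobenzoic anhydride | O=C(OC(=O)c1c(Cl)cc(Cl)cc1Cl)[C@H](C)[C@H](C)O[Si](C)(C)C(C)(C)C | intermediate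
44 | (1R,2E,4S,6S,8Z,12E)-3,9,13-trimethyl-6-(prop-1-en-2-yl)-4-[(triisopropylsilyl)oxy]cyclotetradeca-2,8,12-trien-1-yl (2R,3S)-3-[(tert-butyldimethylsilyl)oxy]-2-methylbutanoate | C=C(C)[C@H]1C/C=C(/C)CC/C=C(\C)C[C@@H](OC(=O)[C@H](C)[C@H](C)O[Si](C)(C)C(C)(C)C)/C=C(\C)[C@@H](O[Si](C(C)C)(C(C)C)C(C)C)C1 | intermediate
45 | (1R,2E,4S,6S,8Z,12E)-4-hydroxy-3,9,13-trimethyl-6-(prop-1-en-2-yl)cyclotetradeca-2,8,12-trien-1-yl (2R,3S)-3-hydroxy-2-methylbutanoate | C=C(C)[C@H]1C/C=C(/C)CC/C=C(\C)C[C@@H](OC(=O)[C@H](C)[C@H](C)O)/C=C(\C)[C@@H](O)C1 | target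

**Totals**
Total step count: 24.
Longest linear sequence: 15 steps (from 12 through steps 6–14, then steps 19–24).

**Steps most likely to fail, with fallbacks**

Step 21 (the new ring closure). The risks are the exo mode giving a 13-membered ring, simple hydrosilylation of the aldehyde, and low or reversed face selectivity at C13. The fallback uses known chemistry, sets out from 38 and comes back at 41. Compound 38 is treated with Cp2Zr(H)Cl (about 2.5 equiv, THF, rt), which reduces the Weinreb amide to the zirconium-bound hemiaminal and hydrozirconates the methyl alkyne with zirconium on C12, away from the branched C10. Addition of I2 at −20 °C and aqueous work-up give (3S,5Z,9E,12R,13E)-14-iodo-6,10-dimethyl-3-(prop-1-en-2-yl)-12-[(triethylsilyl)oxy]pentadeca-5,9,13-trienal F1. Nozaki–Hiyama–Kishi ring closure (CrCl2, NiCl2 1 mol %, DMSO/THF, 0.003 M) then gives (2E,4R,6E,10Z,13S)-2,6,10-trimethyl-13-(prop-1-en-2-yl)-4-[(triethylsilyl)oxy]cyclotetradeca-2,6,10-trien-1-ol F2 as a mixture of carbinol epimers. Dess–Martin oxidation converts both epimers to (2E,4R,6E,10Z,13S)-2,6,10-trimethyl-13-(prop-1-en-2-yl)-4-[(triethylsilyl)oxy]cyclotetradeca-2,6,10-trien-1-one F3. Reduction with (R)-2-methyl-CBS-oxazaborolidine and catecholborane (toluene, −78 °C) gives (1S,2E,4R,6E,10Z,13S)-2,6,10-trimethyl-13-(prop-1-en-2-yl)-4-[(triethylsilyl)oxy]cyclotetradeca-2,6,10-trien-1-ol F4, and i-Pr3SiOTf with 2,6-lutidine converts it to 41.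

Step 5 (Zhao olefination). The risks are a modest yield from the unstable iodo ylide and incomplete Z selectivity with an aldehyde that is unbranched at the α-carbon. The fallback sets out from 5 and comes back at 38. Dibromo-olefination of 5 (CBr4, PPh3, CH2Cl2, 0 °C) gives (3S)-6,6-dibromo-N-methoxy-N-methyl-3-(prop-1-en-2-yl)hex-5-enamide F5. Negishi trans-selective monomethylation (Me2Zn, Pd(DPEphos)Cl2 3 mol %, THF/DMF, rt) replaces only the bromine trans to the chain and gives (3S,5Z)-6-bromo-N-methoxy-N-methyl-3-(prop-1-en-2-yl)hept-5-enamide F6. Iodide 25 is converted (t-BuLi, Et2O, −78 °C, then ZnCl2) into chloro{(3E,6R)-4-methyl-6-[(triethylsilyl)oxy]non-3-en-7-yn-1-yl}zinc F7, and Negishi coupling of F6 with F7 (Pd(t-Bu3P)2 3 mol %, THF, rt, retention of geometry) gives 38.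

Step 7 (carboalumination, then alanate opening of oxirane). The risks are competing butyl transfer from the alanate, Lewis-acid damage to the silyl ether, and a moderate yield in the epoxide opening. The fallback sets out from 13 and comes back at 17. The same carboalumination (through 15) is quenched with I2 (THF, −30 °C) to give tert-butyl{[(3E)-4-iodo-3-methylbut-3-en-1-yl]oxy}dimethylsilane F8. Suzuki–Miyaura coupling with potassium vinyltrifluoroborate (Pd(dppf)Cl2, Cs2CO3, THF/H2O, 70 °C) gives tert-butyldimethyl{[(3E)-3-methylhexa-3,5-dien-1-yl]oxy}silane F9. 9-BBN (THF, 0 °C → rt) adds only to the terminal vinyl group, with boron on the terminal carbon, and NaOH/H2O2 oxidation gives 17.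

Further compounds
F1 | step 21 | (3S,5Z,9E,12R,13E)-14-iodo-6,10-dimethyl-3-(prop-1-en-2-yl)-12-[(triethylsilyl)oxy]pentadeca-5,9,13-trienal | C=C(C)[C@H](CC=O)C/C=C(/C)CC/C=C(\C)C[C@@H](O[Si](CC)(CC)CC)/C=C(\C)I
F2 | step 21 | (2E,4R,6E,10Z,13S)-2,6,10-trimethyl-13-(prop-1-en-2-yl)-4-[(triethylsilyl)oxy]cyclotetradeca-2,6,10-trien-1-ol (carbinol epimers) | C=C(C)[C@H]1C/C=C(/C)CC/C=C(\C)C[C@@H](O[Si](CC)(CC)CC)/C=C(\C)C(O)C1
F3 | step 21 | (2E,4R,6E,10Z,13S)-2,6,10-trimethyl-13-(prop-1-en-2-yl)-4-[(triethylsilyl)oxy]cyclotetradeca-2,6,10-trien-1-one | C=C(C)[C@H]1C/C=C(/C)CC/C=C(\C)C[C@@H](O[Si](CC)(CC)CC)/C=C(\C)C(=O)C1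
F4 | step 21 | (1S,2E,4R,6E,10Z,13S)-2,6,10-trimethyl-13-(prop-1-en-2-yl)-4-[(triethylsilyl)oxy]cyclotetradeca-2,6,10-trien-1-ol | C=C(C)[C@H]1C/C=C(/C)CC/C=C(\C)C[C@@H](O[Si](CC)(CC)CC)/C=C(\C)[C@@H](O)C1
F5 | step 5 | (3S)-6,6-dibromo-N-methoxy-N-methyl-3-(prop-1-en-2-yl)hex-5-enamide | C=C(C)[C@H](CC(=O)N(C)OC)CC=C(Br)Br
F6 | step 5 | (3S,5Z)-6-bromo-N-methoxy-N-methyl-3-(prop-1-en-2-yl)hept-5-enamide | C=C(C)[C@H](CC(=O)N(C)OC)C/C=C(/C)Br
F7 | step 5 | chloro{(3E,6R)-4-methyl-6-[(triethylsilyl)oxy]non-3-en-7-yn-1-yl}zinc | Cl[Zn]CC/C=C(\C)C[C@@H](O[Si](CC)(CC)CC)C#CC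
F8 | step 7 | tert-butyl{[(3E)-4-iodo-3-methylbut-3-en-1-yl]oxy}dimethylsilane | I/C=C(\C)CCO[Si](C)(C)C(C)(C)C
F9 | step 7 | tert-butyldimethyl{[(3E)-3-methylhexa-3,5-dien-1-yl]oxy}silane | C=C/C=C(\C)CCO[Si](C)(C)C(C)(C)C
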